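# Proposed total synthesis of pakyonol by nitro-activated SNAr macrocyclisation

## Analysis of the target

Pakyonol (19) is a macrocyclic bis(bibenzyl). Four benzene rings (A–D) are held in a 20-membered ring by two CH2CH2 bridges (ring D to ring A, ring B to ring C) and two diaryl ether oxygens (ring A to ring B, ring C to ring D). Taking the bridge-bearing carbon as C1 in every ring, ring A has the ether oxygen at C3 and a methoxy group at C4, ring B has the ether oxygen at C4, ring C has the free hydroxyl at C3 and the ether oxygen at C4, and ring D has the ether oxygen at C3. There is no stereocentre and the structure carries no stereodescriptor; the bridged rings are taken to rotate freely in a ring of this size, so no stereochemical problem has to be solved. The sensitive features are the electron-rich phenol of ring C, the oxidisable alkoxyarenes and benzylic positions, and the need to keep the ring A methyl ether while other phenols are unmasked. The difficulty is twofold: a 20-membered ring must be closed against oligomerisation, and a diaryl ether must be made at C4 of ring C, a carbon with an oxygen substituent beside it and no activating group, where copper-mediated etherification is poor. The strategy rests on that same ortho relationship: C3 of ring C can carry a nitro group that activates a fluoride at C4 for nucleophilic aromatic substitution and is afterwards converted into the C3 hydroxyl. Ring B, in contrast, has its bridge para to the ether oxygen, so a carbonyl group at the future benzylic carbon can activate the other ether formation at the very start.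

## Retrosynthetic reasoning

**19 back to 16.** The last operations change only the substituent at C3 of ring C: the phenol 19 comes from diazonium salt 18, this from aniline 17, and this from nitro compound 16. The detour is accepted because the nitro group is what makes the ring-closing ether bond easy, and nothing else in 16 is reducible or diazotisable, so no protection is needed.

**16 back to 15.** The bond between the ring D oxygen and C4 of ring C is cut. Of the two ether bonds it is the one next to the future hydroxyl, so only here can an ortho activator be placed and later turned into a group the target needs. The cut opens the macrocycle to a chain, 15, with exactly one phenol and one activated fluoride. The forward reaction has to form this C–O bond intramolecularly in preference to chain growth.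

**15 back to 14.** The ring D phenol is masked as its benzyl ether. It must not be a free nucleophile while the fluoronitro ring is being attached under basic conditions, and the benzyl group can be taken off by a Lewis acid without touching fluoride, nitro group or methyl ether.

**14 back to 10 and 11.** The ring B–ring C bridge is cut at its central C–C bond, giving the nitrostilbene 13 and, behind it, phosphonium salt 10 and the commercial aldehyde 11. The fluoronitro ring therefore enters last and as the electrophile, so that it meets base only as a pre-formed ylide (12). The alkene must then be saturated by a hydrogen transfer that spares nitro group, fluoride and benzyl ether.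

**10 back to 8.** Functional group changes only: the phosphonium salt 10 from benzylic alcohol 9, and 9 from ester 8.

**8 back to 5 and 2.** The ring D–ring A bridge is cut in the same way, through stilbene 7, into aldehyde 5 and phosphonium salt 2 (ylide 6). Doing this before the ester is touched means the two carbonyl carbons of 5 never compete.

**5 back to 3 and 4.** The ring A–ring B ether is cut at C4 of ring B. The ester of 4 sits para to fluorine, activates the substitution by the phenol of isovanillin (3), and then becomes the benzylic carbon of the second bridge. An ester is chosen instead of a second aldehyde so that 5 has two distinguishable carbonyl groups.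

**2 back to 1.** The ring D building block 2 is one step from commercial 3-benzyloxybenzyl alcohol (1).

## Alternatives that were turned down

**Alternative 1:** Ring A is built instead of bought. Two ring bonds of ring A, C1–C2 and C5–C6, are disconnected, leading to 4-(3-bromophenyl)butanal A1 and the aryloxy enone A2, which already carries rings B and C. In the forward direction the pyrrolidine enamine of A1 would add in conjugate fashion to A2, and the methyl ketone would then condense with the aldehyde (Robinson-type annulation). The product is the 6-aryloxy-4-substituted cyclohex-2-enone A3, a racemic mixture of diastereomers.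
- For it: the 1,3,4 pattern of ring A is written into the open-chain partners; the ring A–ring B oxygen is attached with no aromatic substitution at all; the C–C bond formations are robust and metal-free. On the ring A–ring B ether it is as good as the chosen route.
- Against it: ring A with exactly this pattern is available as isovanillin (3), so steps are spent on a ring that costs nothing. The two stereocentres of A3 are made only to be destroyed. A3 must still be dehydrogenated to the phenol and O-methylated. A2 is a donor-substituted acceptor, less electrophilic and prone to polymerise.
- Decisive point: the macrocycle is still open after the key step. The unactivated ring D bromide would then have to be coupled with a ring C phenol flanked by a benzyloxy group, by metal-mediated etherification under macrocyclisation conditions.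
- Comparison: the chosen route puts its key step on the ring closure itself and makes the hard ether bond by an activated, ionic substitution.

**Alternative 2:** Ring B is built in the ring-closing step. Two ring bonds of ring B, C1–C6 and C2–C3, are disconnected, giving the open-chain diene–ynone A4, with a 2-aryloxybutadiene on the ring A oxygen and a terminal ynone on the ring C side chain. Heating at high dilution would bring about an intramolecular Diels–Alder reaction, and DDQ would dehydrogenate the cyclohexadiene to the macrocyclic aryl ketone A5, whose carbonyl lies on the bridge next to ring B.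
- For it: ring construction and macrocyclisation coincide, and the donor on the diene and the acceptor on the alkyne favour the para orientation the target needs. The endgame is shorter than that of the chosen route, since one hydrogenolysis could remove both the benzylic ketone and the benzyl ether and there is no nitro group to convert.
- Against it: a tether of this length gives no entropic help, so the cycloaddition has the rate of an intermolecular one and needs heat. Under heat 2-aryloxydienes dimerise and polymerise and terminal ynones pick up nucleophiles. The tether could override the electronic preference and give the meta-bridged isomer. The enol-ether diene is acid-labile and laborious to prepare. The ring C–ring D ether must already be present in A4, so the unactivated, ortho-oxygenated etherification is only moved earlier, not avoided.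
- Comparison: the chosen route is weaker in the endgame, but all four rings are purchased, the ring closure has a single possible regiochemical outcome, and it runs near room temperature.

**Alternative 3:** The ring A–ring B ether is the ring-closing bond and is made oxidatively. The bond between the ether oxygen and C3 of ring A is cut, giving the open-chain bisphenol A6 (ring A as a 2,6-dibromophenol, ring B as a 2,6-dichlorophenol, ring C oxygen benzylated). Anodic oxidation in methanol would make the dibromophenol electrophilic; the ring B phenol oxygen would attack a bromine-bearing carbon with loss of bromide, and zinc reduction of the dienone would return the phenol, giving the macrocyclic bromo dichloro phenol A7.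
- For it: the conditions are mild and biomimetic, and the halogens steer the coupling to oxygen. The endgame (O-methylation, then one hydrogenolysis that removes three halogens and the benzyl group) is at least as short as that of the chosen route and needs no diazonium chemistry.
- Against it: four halogens have to be installed on two rings first. The ring C–ring D ether, the hard one, still has to be made beforehand at an unactivated carbon. The two phenols are told apart only by their oxidation potentials. The dialkoxy ring C is itself oxidisable. Phenol oxidation also gives C–C coupling and methanol adducts. Ring closure at an electrode in dilute solution is slow and needs special equipment.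
- Comparison: the chosen route forms the ring A–ring B ether in the first step by an ordinary substitution and closes the ring at the other ether by a two-electron process with one reactive site.

Key step: step 10

## Route

Remark on the chemistry: 19 is drawn without stereodescriptors and is treated as achiral. Alkenes 7 and 13 are carried as E/Z mixtures, because both isomers are reduced to the same bridge.

Step 1
Reactants: 1 [3-(benzyloxy)phenyl]methanol (3-benzyloxybenzyl alcohol)
Product: 2 [3-(benzyloxy)benzyl]triphenylphosphonium bromide
Conditions: PPh3·HBr, MeCN, reflux
Reagents that add atoms: triphenylphosphine hydrobromide, Br.c1ccc(cc1)P(c1ccccc1)c1ccccc1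
Why: The acidic phosphonium hydrobromide ionises the benzylic alcohol, bromide takes the benzylic carbon and PPh3 quaternises the bromide in the same pot (nucleophilic substitution, phosphonium salt formation). The aryl benzyl ether is inert to this weak acid.

Step 2
Reactants: 3 isovanillin (3-hydroxy-4-methoxybenzaldehyde); 4 methyl 4-fluorobenzoate
Product: 5 methyl 4-(5-formyl-2-methoxyphenoxy)benzoate
Conditions: K2CO3, DMF, 140 °C
Reagents that add atoms: none
Why: Nucleophilic aromatic substitution: the phenoxide of 3 adds para to the ester, whose carbonyl stabilises the Meisenheimer complex, and fluoride leaves. The aldehyde of 3 is not enolisable and carbonate is not nucleophilic enough to attack either carbonyl group.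

Step 3
Reactants: 2 [3-(benzyloxy)benzyl]triphenylphosphonium bromide; 5 methyl 4-(5-formyl-2-methoxyphenoxy)benzoate
Product: 7 methyl 4-(5-{2-[3-(benzyloxy)phenyl]ethenyl}-2-methoxyphenoxy)benzoate (E/Z mixture), via benzylidenephosphorane ylide 6 (not isolated)
Conditions: NaN(SiMe3)2 (slightly less than 1 equiv to 2), THF, 0 °C; then 5, 0 °C to rt
Reagents that add atoms: none
Why: Wittig olefination: the semistabilised ylide is formed completely before the aldehyde is added, so the ester never meets free base, and it adds to the aldehyde far faster than to the ester. The alkene geometry is not controlled and need not be, since the double bond is reduced in the next step.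

Step 4
Reactants: 7 methyl 4-(5-{2-[3-(benzyloxy)phenyl]ethenyl}-2-methoxyphenoxy)benzoate (E/Z mixture)
Product: 8 methyl 4-(5-{2-[3-(benzyloxy)phenyl]ethyl}-2-methoxyphenoxy)benzoate
Conditions: TsNHNH2 (excess, in portions), NaOAc, DME/H2O, reflux
Reagents that add atoms: none
Why: Diimide reduction: HN=NH released by thermal fragmentation of the sulfonyl hydrazide delivers two hydrogens to the C=C bond in a concerted syn transfer. It is chosen over hydrogenation on palladium because the benzyl ether must stay, and the ester is untouched in the acetate buffer.

Step 5
Reactants: 8 methyl 4-(5-{2-[3-(benzyloxy)phenyl]ethyl}-2-methoxyphenoxy)benzoate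
Product: 9 [4-(5-{2-[3-(benzyloxy)phenyl]ethyl}-2-methoxyphenoxy)phenyl]methanol
Conditions: LiAlH4, THF, 0 °C
Reagents that add atoms: none
Why: Hydride reduction of the aryl ester to the primary benzylic alcohol. Aryl ethers and the benzyl ether do not react with LiAlH4 at this temperature.

Step 6
Reactants: 9 [4-(5-{2-[3-(benzyloxy)phenyl]ethyl}-2-methoxyphenoxy)phenyl]methanol
Product: 10 [4-(5-{2-[3-(benzyloxy)phenyl]ethyl}-2-methoxyphenoxy)benzyl]triphenylphosphonium bromide
Conditions: PPh3·HBr, MeCN, reflux
Reagents that add atoms: triphenylphosphine hydrobromide, Br.c1ccc(cc1)P(c1ccccc1)c1ccccc1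
Why: Same substitution and quaternisation as in step 1, helped here by the para aryloxy group, which stabilises the benzylic cation. No alkene is present, and the methyl, benzyl and diaryl ethers tolerate the weak acid.

Step 7
Reactants: 10 [4-(5-{2-[3-(benzyloxy)phenyl]ethyl}-2-methoxyphenoxy)benzyl]triphenylphosphonium bromide; 11 4-fluoro-3-nitrobenzaldehyde
Product: 13 4-{2-[3-(benzyloxy)phenyl]ethyl}-2-{4-[2-(4-fluoro-3-nitrophenyl)ethenyl]phenoxy}-1-methoxybenzene (E/Z mixture), via ring B benzylidenephosphorane ylide 12 (not isolated)
Conditions: NaN(SiMe3)2 (0.95 equiv), THF, 0 °C; then 11, −78 °C to rt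
Reagents that add atoms: none
Why: Wittig olefination with the ylide pre-formed from a slight deficit of a non-nucleophilic amide base, so the doubly activated fluoride of 11 never meets free base; addition of the ylide to the very electrophilic aldehyde at low temperature is much faster than attack at C–F. The benzyl ether keeps the ring D oxygen from competing as a nucleophile.

Step 8
Reactants: 13 4-{2-[3-(benzyloxy)phenyl]ethyl}-2-{4-[2-(4-fluoro-3-nitrophenyl)ethenyl]phenoxy}-1-methoxybenzene (E/Z mixture)
Product: 14 4-{2-[3-(benzyloxy)phenyl]ethyl}-2-{4-[2-(4-fluoro-3-nitrophenyl)ethyl]phenoxy}-1-methoxybenzene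
Conditions: KO2CN=NCO2K (excess, in portions), AcOH, THF/MeOH, rt
Reagents that add atoms: none
Why: Diimide reduction: diimide reduces the nonpolar C=C bond and leaves the nitro group, the C–F bond and the benzyl ether alone, whereas hydrogenation on palladium would reduce the nitro group and cleave the benzyl ether. Generating diimide from the azodicarboxylate with acid at room temperature keeps hydrazide, sulfinate and hydroxide nucleophiles away from the activated fluoride.

Step 9
Reactants: 14 4-{2-[3-(benzyloxy)phenyl]ethyl}-2-{4-[2-(4-fluoro-3-nitrophenyl)ethyl]phenoxy}-1-methoxybenzene
Product: 15 3-[2-(3-{4-[2-(4-fluoro-3-nitrophenyl)ethyl]phenoxy}-4-methoxyphenyl)ethyl]phenol (seco fluoronitro phenol)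
Conditions: BCl3, C6HMe5, CH2Cl2, −78 °C; aqueous work-up
Reagents that add atoms: none
Why: Lewis acid debenzylation: BCl3 activates the benzylic ether oxygen and the benzyl cation is passed to pentamethylbenzene (Friedel–Crafts scavenging), so it cannot alkylate rings A or D. The methyl and diaryl ethers are much slower at −78 °C, and because the method is neither basic nor reducing, fluoride and nitro group survive and the phenol is not exposed to base before the dilution step.

Step 10
Reactants: 15 3-[2-(3-{4-[2-(4-fluoro-3-nitrophenyl)ethyl]phenoxy}-4-methoxyphenyl)ethyl]phenol
Product: 16 nitro macrocycle (pakyonol skeleton with NO2 in place of the ring C hydroxyl)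
Conditions: K2CO3, 4 Å MS, DMF, slow addition of 15 to about 0.002 M final concentration, rt to 45 °C
Reagents that add atoms: none
Why: Carbonate deprotonates the only phenol of 15; the ring D phenoxide adds to C4 of ring C to give a Meisenheimer complex whose negative charge is taken up by the ortho nitro group, and loss of fluoride restores the arene (addition–elimination SNAr). The closest known reaction type is the intramolecular SNAr macroetherification of phenols onto ortho-nitro aryl fluorides that bear only an alkyl chain para to fluorine, used for macrocyclic diaryl ethers. One ring is closed, the 20-membered macrocycle, by C–O bond formation between the ring D oxygen and C4 of ring C, an end-to-end closure of a chain of four rigid arenes joined by two flexible ethylene hinges and one ether. No stereocentre is formed. The step needs site selectivity and chemoselectivity, and both are built into 15: there is one phenol and one activated leaving group, while the ring A–ring B ether, the methyl ether and all other ring positions are inert under these conditions. It also needs ring closure to win over intermolecular etherification, which slow addition into dilute suspension secures by keeping the standing phenoxide concentration low. The mild temperature allowed by nitro activation keeps hydrolysis of the fluoride and ether exchange out.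

Step 11
Reactants: 16 nitro macrocycle
Product: 17 amino macrocycle (pakyonol skeleton with NH2 in place of the ring C hydroxyl)
Conditions: H2 (1 atm), Pd/C, EtOAc/MeOH, rt
Reagents that add atoms: none
Why: Catalytic hydrogenation of the aryl nitro group to the aniline. No benzyl ether or halogen is left, and diaryl ethers and bibenzyl bridges are stable to these conditions.

Step 12
Reactants: 17 amino macrocycle
Product: 19 pakyonol, via macrocyclic arenediazonium tetrafluoroborate 18 (not isolated)
Conditions: t-BuONO, HBF4·OEt2, MeCN, −10 °C; then Cu(NO3)2·3H2O (large excess), Cu2O, H2O, rt
Reagents that add atoms: water, O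
Why: Diazotisation followed by copper-mediated hydroxydediazoniation: monovalent copper from Cu2O reduces the diazonium ion to an aryl radical with loss of N2, and the radical is hydroxylated by ligand transfer from the aquo complex of divalent copper, present in large excess. The fast capture at room temperature is meant to outrun attack of the radical on ring D and hydrogen abstraction; acetonitrile is used because it is a poor hydrogen donor.

## Compound list

1 | [3-(benzyloxy)phenyl]methanol (3-benzyloxybenzyl alcohol) | OCc1cccc(OCc2ccccc2)c1 | starting material
2 | [3-(benzyloxy)benzyl]triphenylphosphonium bromide | [Br-].c1ccc(cc1)COc1cccc(C[P+](c2ccccc2)(c2ccccc2)c2ccccc2)c1 | intermediate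
3 | isovanillin (3-hydroxy-4-methoxybenzaldehyde) | COc1ccc(C=O)cc1O | starting material
4 | methyl 4-fluorobenzoate | COC(=O)c1ccc(F)cc1 | starting material
5 | methyl 4-(5-formyl-2-methoxyphenoxy)benzoate | COC(=O)c1ccc(Oc2cc(C=O)ccc2OC)cc1 | intermediate
6 | [3-(benzyloxy)benzylidene]triphenylphosphorane | c1ccc(cc1)COc1cccc(C=P(c2ccccc2)(c2ccccc2)c2ccccc2)c1 | intermediate (not isolated)
7 | methyl 4-(5-{2-[3-(benzyloxy)phenyl]ethenyl}-2-methoxyphenoxy)benzoate, E/Z mixture | COC(=O)c1ccc(Oc2cc(C=Cc3cccc(OCc4ccccc4)c3)ccc2OC)cc1 | intermediate
8 | methyl 4-(5-{2-[3-(benzyloxy)phenyl]ethyl}-2-methoxyphenoxy)benzoate | COC(=O)c1ccc(Oc2cc(CCc3cccc(OCc4ccccc4)c3)ccc2OC)cc1 | intermediate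
9 | [4-(5-{2-[3-(benzyloxy)phenyl]ethyl}-2-methoxyphenoxy)phenyl]methanol | OCc1ccc(Oc2cc(CCc3cccc(OCc4ccccc4)c3)ccc2OC)cc1 | intermediate
10 | [4-(5-{2-[3-(benzyloxy)phenyl]ethyl}-2-methoxyphenoxy)benzyl]triphenylphosphonium bromide | [Br-].COc1ccc(CCc2cccc(OCc3ccccc3)c2)cc1Oc1ccc(C[P+](c2ccccc2)(c2ccccc2)c2ccccc2)cc1 | intermediate
11 | 4-fluoro-3-nitrobenzaldehyde | O=Cc1ccc(F)c([N+](=O)[O-])c1 | starting material
12 | [4-(5-{2-[3-(benzyloxy)phenyl]ethyl}-2-methoxyphenoxy)benzylidene]triphenylphosphorane | COc1ccc(CCc2cccc(OCc3ccccc3)c2)cc1Oc1ccc(C=P(c2ccccc2)(c2ccccc2)c2ccccc2)cc1 | intermediate (not isolated)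
13 | 4-{2-[3-(benzyloxy)phenyl]ethyl}-2-{4-[2-(4-fluoro-3-nitrophenyl)ethenyl]phenoxy}-1-methoxybenzene, E/Z mixture | COc1ccc(CCc2cccc(OCc3ccccc3)c2)cc1Oc1ccc(C=Cc2ccc(F)c([N+](=O)[O-])c2)cc1 | intermediate
14 | 4-{2-[3-(benzyloxy)phenyl]ethyl}-2-{4-[2-(4-fluoro-3-nitrophenyl)ethyl]phenoxy}-1-methoxybenzene | COc1ccc(CCc2cccc(OCc3ccccc3)c2)cc1Oc1ccc(CCc2ccc(F)c([N+](=O)[O-])c2)cc1 | intermediate
15 | 3-[2-(3-{4-[2-(4-fluoro-3-nitrophenyl)ethyl]phenoxy}-4-methoxyphenyl)ethyl]phenol (seco fluoronitro phenol) | Oc1cccc(CCc2ccc(OC)c(Oc3ccc(CCc4ccc(F)c([N+](=O)[O-])c4)cc3)c2)c1 | intermediate
16 | nitro macrocycle (pakyonol skeleton, NO2 at C3 of ring C in place of OH) | COc1ccc2cc1Oc1ccc(cc1)CCc1ccc(c([N+](=O)[O-])c1)Oc1cccc(c1)CC2 | intermediate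
17 | amino macrocycle (pakyonol skeleton, NH2 at C3 of ring C in place of OH) | COc1ccc2cc1Oc1ccc(cc1)CCc1ccc(c(N)c1)Oc1cccc(c1)CC2 | intermediate
18 | macrocyclic arenediazonium tetrafluoroborate (N2+ at C3 of ring C) | COc1ccc2cc1Oc1ccc(cc1)CCc1ccc(c([N+]#N)c1)Oc1cccc(c1)CC2.F[B-](F)(F)F | intermediate (not isolated)
19 | pakyonol | COc1ccc2cc1Oc1ccc(cc1)CCc1ccc(c(O)c1)Oc1cccc(c1)CC2 | target

## Step count and points of risk

Total step count: 12 (steps 1–12). Longest linear sequence: 11 steps, from isovanillin (3) through steps 2–12 to 19. Step 1 is a one-step side branch.

**Step 10 (key step).** Most likely failure: chain growth by intermolecular etherification, leading to cyclic dimers and oligomers, competes with ring closure. This gets worse if the fluoride, activated by a single nitro group and carrying an alkyl chain para to it, reacts so slowly that more heat and time are needed, which also lets traces of water hydrolyse the fluoride.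
Fallback: the order of the last two bond formations is inverted, so the ether is made between two molecules and the ring is closed at the ring B–ring C bridge. The fallback sets out from alcohol 9 and returns to the route at 16.
- Hydrogenolysis of the benzyl ether of 9 (H2, Pd/C, EtOAc) would give 3-(2-{3-[4-(hydroxymethyl)phenoxy]-4-methoxyphenyl}ethyl)phenol F1.
- The phenoxide of F1 (K2CO3, DMF, rt) would displace the fluoride of 11, which is activated by both the nitro and the formyl group, to give 4-[3-(2-{3-[4-(hydroxymethyl)phenoxy]-4-methoxyphenyl}ethyl)phenoxy]-3-nitrobenzaldehyde F2.
- PPh3·HBr in MeCN would convert the benzylic alcohol into {4-[5-(2-{3-[(4-formyl-2-nitrophenyl)oxy]phenyl}ethyl)-2-methoxyphenoxy]benzyl}triphenylphosphonium bromide F3.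
- An intramolecular Wittig reaction at high dilution (K2CO3, 18-crown-6, CH2Cl2, slow addition) would close the ring to the macrocyclic nitrostilbene F4.
- Diimide reduction as in step 8 would give 16.

**Step 12.** Most likely failure: after loss of nitrogen the aryl radical or cation is not captured by water but attacks the neighbouring ring D across the ether oxygen (Pschorr-type ring closure), or abstracts hydrogen from the medium.
Fallback: the C–O bond is made by cross-coupling instead of solvolysis. Starting from 17, diazotisation as in step 12 (through 18) in the presence of KI would give the macrocyclic aryl iodide F5 (iodine at C3 of ring C), since iodide captures the intermediate much faster than ring D can. Palladium-catalysed hydroxylation (Pd2(dba)3, t-BuXPhos, KOH, dioxane/H2O, 100 °C) would then give 19.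

**Step 8.** Most likely failure: incomplete hydrogen transfer, because diimide disproportionates faster than it reduces a conjugated disubstituted alkene. On the long exposure then needed, nucleophiles in the medium may displace the activated fluoride.
Fallback: the bridge is put in already saturated by sp3–sp2 coupling, so that no alkene ever accompanies the fluoronitro ring; this also bypasses step 7. Starting from phosphonium salt 10, a Wittig reaction with aqueous formaldehyde (K2CO3, CH2Cl2/H2O) would give the styrene 4-{2-[3-(benzyloxy)phenyl]ethyl}-2-(4-ethenylphenoxy)-1-methoxybenzene F6. Hydroboration with 9-BBN in THF would give the B-alkyl-9-borabicyclo[3.3.1]nonane F7, used without isolation. Suzuki–Miyaura coupling with 4-bromo-1-fluoro-2-nitrobenzene (Pd(dppf)Cl2, K3PO4, DMF, 50 °C) would return the route at 14.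

**Step 2.** Most likely failure: substitution is slow at a ring activated only by an ester, so that at the temperature required the phenoxide attacks the ester methyl group or water carried by the carbonate hydrolyses the ester.
Fallback: the same ether is made by copper catalysis instead of addition–elimination. Starting from 3, Ullmann coupling with methyl 4-iodobenzoate (CuI, N,N-dimethylglycine, Cs2CO3, dioxane, 90 °C) would give 5 directly, with no new intermediate.

## Further compounds

F1 | step 10 | 3-(2-{3-[4-(hydroxymethyl)phenoxy]-4-methoxyphenyl}ethyl)phenol | OCc1ccc(Oc2cc(CCc3cccc(O)c3)ccc2OC)cc1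
F2 | step 10 | 4-[3-(2-{3-[4-(hydroxymethyl)phenoxy]-4-methoxyphenyl}ethyl)phenoxy]-3-nitrobenzaldehyde | OCc1ccc(Oc2cc(CCc3cccc(Oc4ccc(C=O)cc4[N+](=O)[O-])c3)ccc2OC)cc1
F3 | step 10 | {4-[5-(2-{3-[(4-formyl-2-nitrophenyl)oxy]phenyl}ethyl)-2-methoxyphenoxy]benzyl}triphenylphosphonium bromide | [Br-].COc1ccc(CCc2cccc(Oc3ccc(C=O)cc3[N+](=O)[O-])c2)cc1Oc1ccc(C[P+](c2ccccc2)(c2ccccc2)c2ccccc2)cc1
F4 | step 10 | macrocyclic nitrostilbene (16 with CH=CH between rings B and C, E/Z mixture) | COc1ccc2cc1Oc1ccc(cc1)C=Cc1ccc(c([N+](=O)[O-])c1)Oc1cccc(c1)CC2
F5 | step 12 | macrocyclic aryl iodide (pakyonol skeleton, iodine at C3 of ring C in place of OH) | COc1ccc2cc1Oc1ccc(cc1)CCc1ccc(c(I)c1)Oc1cccc(c1)CC2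
F6 | step 8 | 4-{2-[3-(benzyloxy)phenyl]ethyl}-2-(4-ethenylphenoxy)-1-methoxybenzene | C=Cc1ccc(Oc2cc(CCc3cccc(OCc4ccccc4)c3)ccc2OC)cc1
F7 | step 8 | 9-{2-[4-(5-{2-[3-(benzyloxy)phenyl]ethyl}-2-methoxyphenoxy)phenyl]ethyl}-9-borabicyclo[3.3.1]nonane | COc1ccc(CCc2cccc(OCc3ccccc3)c2)cc1Oc1ccc(CCB2C3CCCC2CCC3)cc1
F0 | step 2 | none | none
A1 | alternative 1 | 4-(3-bromophenyl)butanal | O=CCCCc1cccc(Br)c1
A2 | alternative 1 | 3-(4-{2-[3-(benzyloxy)-4-(tert-butyldimethylsilyloxy)phenyl]ethyl}phenoxy)but-3-en-2-one | CC(=O)C(=C)Oc1ccc(CCc2ccc(O[Si](C)(C)C(C)(C)C)c(OCc3ccccc3)c2)cc1
A3 | alternative 1 | 6-(4-{2-[3-(benzyloxy)-4-(tert-butyldimethylsilyloxy)phenyl]ethyl}phenoxy)-4-[2-(3-bromophenyl)ethyl]cyclohex-2-en-1-one (racemic mixture of diastereomers) | O=C1C=CC(CCc2cccc(Br)c2)CC1Oc1ccc(CCc2ccc(O[Si](C)(C)C(C)(C)C)c(OCc3ccccc3)c2)cc1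
A4 | alternative 2 | 1-{3-(benzyloxy)-4-[3-(2-{3-(buta-1,3-dien-2-yloxy)-4-methoxyphenyl}ethyl)phenoxy]phenyl}but-3-yn-2-one | C=CC(=C)Oc1cc(CCc2cccc(Oc3ccc(CC(=O)C#C)cc3OCc3ccccc3)c2)ccc1OC
A5 | alternative 2 | macrocyclic aryl ketone (O-benzyl pakyonol skeleton with C=O on the bridge carbon attached to ring B) | COc1ccc2cc1Oc1ccc(cc1)C(=O)Cc1ccc(c(OCc3ccccc3)c1)Oc1cccc(c1)CC2
A6 | alternative 3 | 2,6-dibromo-4-[2-(3-{2-(benzyloxy)-4-[2-(3,5-dichloro-4-hydroxyphenyl)ethyl]phenoxy}phenyl)ethyl]phenol | Oc1c(Br)cc(CCc2cccc(Oc3ccc(CCc4cc(Cl)c(O)c(Cl)c4)cc3OCc3ccccc3)c2)cc1Br
A7 | alternative 3 | macrocyclic bromo dichloro phenol (O-benzyl on ring C, free OH and Br on ring A, two Cl on ring B) | Oc1c(Br)cc2cc1Oc1c(Cl)cc(cc1Cl)CCc1ccc(c(OCc3ccccc3)c1)Oc1cccc(c1)CC2
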